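**Retrosynthetic overview**
1. Target 25 ← global desilylation ← two esterifications with retention on the all-cis diol 16 (angelate on the allylic O-4, then the TBS-protected (E)-4-hydroxytiglate on the α-ketol O-6) ← hydrogenation of the isopropenyl diol 15.
2. Key disconnection: the ring bond C-4–C-5. A 2,3-disubstituted furan is opened by 1O2/Me2S to a (Z)-4-oxo-enal, and its aldehyde is allylated in the same flask by a six-membered cyclic allylboronate that hangs on O-6 (boron tether, removed with MeOH).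
3. Enabling feature: ring atoms C-4, C-5, C-6 carry O, isopropyl, O all-cis. O-4 and O-6 (1,3-cis) can sit on one boron as a 1,3,2-dioxaborinane (a 2,4-dioxa-3-borabicyclo[3.3.1]nonenone), the C-5 substituent is the transposed allyl unit, and C-1(=O)–C-2=C-3–C-4(O) is an opened furan.
4. Cyclic allylboronate 11 ← boron-tethered RCM of (S)-furyl vinyl carbinol 5 with methallylboronate 9; 5 ← enantioselective vinylation of furaldehyde 4 ← furan-3-ylmethanol 1.
5. Ring order: furan (bought) → 1,2-oxaborinine (RCM, temporary) → cyclohexenone + dioxaborinane in the key step (furan and oxaborinine open) → boron removed; side-chain acid 23 by Wittig olefination.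

Key step: step 6

Remark: ring positions follow the cyclohex-2-en-1-one numbering of the target (C-1 ketone, C-2 bearing CH2OH, C-4 angelate, C-5 isopropyl, C-6 hydroxytiglate); the target is read as the all-cis (4S,5S,6S) isomer with a (Z)-angelate and an (E)-4-hydroxy-2-methylbut-2-enoate.

**Step 1**
Reactants: 1 furan-3-ylmethanol
Product: 3 3-(hydroxymethyl)furan-2-carbaldehyde, via dilithio species 2 (not isolated)
Conditions: n-BuLi (2.2 equiv), THF, −78 → 0 °C; DMF, −78 °C → rt; aq. NH4Cl
Reagents that add atoms: N,N-dimethylformamide, CN(C)C=O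
Why: The lithium alkoxide directs the second deprotonation to C-2 (α to the ring oxygen and ortho to CH2OLi), and the 2-lithiofuran is formylated by DMF (directed ortho-lithiation/formylation); no stereocentre is involved.

**Step 2**
Reactants: 3 3-(hydroxymethyl)furan-2-carbaldehyde
Product: 4 3-({[tert-butyl(dimethyl)silyl]oxy}methyl)furan-2-carbaldehyde
Conditions: TBSCl, imidazole, CH2Cl2, 0 °C → rt
Reagents that add atoms: tert-butyldimethylsilyl chloride, CC(C)(C)[Si](C)(C)Cl
Why: Standard silylation of a primary alcohol, done after the lithiation so that no 1,4 O→C silyl migration can occur.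

**Step 3**
Reactants: 4 3-({[tert-butyl(dimethyl)silyl]oxy}methyl)furan-2-carbaldehyde
Product: 5 (1S)-1-[3-({[tert-butyl(dimethyl)silyl]oxy}methyl)furan-2-yl]prop-2-en-1-ol
Conditions: Zn(CH=CH2)2 (from CH2=CHMgBr/ZnCl2, Mg salts removed with 1,4-dioxane), (2S)-(−)-3-exo-(dimethylamino)isoborneol (10 mol %), toluene/Et2O, 0 °C; aq. NH4Cl
Reagents that add atoms: divinylzinc, C=C[Zn]C=C
Why: Amino-alcohol-catalysed enantioselective alkenylzinc addition to a heteroaryl aldehyde, in which the (2S)-ligand–zinc chelate should deliver the vinyl group to the Si face of the formyl group and so set the (S)-carbinol centre that becomes C-6.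

**Step 4**
Reactants: 6 triisopropyl borate; 7 (2-methylprop-2-en-1-yl)magnesium chloride
Product: 9 dipropan-2-yl (2-methylprop-2-en-1-yl)boronate, via chloromagnesium allylborate 8 (not isolated)
Conditions: Et2O/THF, −78 °C; HCl (1 M in Et2O, 1 equiv), −78 °C → rt; filter under Ar; distil
Reagents that add atoms: none
Why: Addition of the allylic Grignard reagent to the trialkyl borate gives the ate complex, which anhydrous HCl breaks down to the allylboronic ester (standard allylboronate preparation); no stereocentre is involved.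

**Step 5**
Reactants: 5 (1S)-1-[3-({[tert-butyl(dimethyl)silyl]oxy}methyl)furan-2-yl]prop-2-en-1-ol; 9 dipropan-2-yl (2-methylprop-2-en-1-yl)boronate
Product: 11 (6S)-6-[3-({[tert-butyl(dimethyl)silyl]oxy}methyl)furan-2-yl]-4-methyl-2-(propan-2-yloxy)-3,6-dihydro-2H-1,2-oxaborinine, via mixed boronic ester 10 (not isolated)
Conditions: 9 (1.5 equiv), CH2Cl2, rt, then vacuum (removal of iPrOH); Grubbs II catalyst (5 mol %), CH2Cl2, 40 °C; volatiles removed, crude 11 kept under Ar
Reagents that add atoms: none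
Why: Alkoxy exchange at boron ties the carbinol to the methallyl unit, and ring-closing metathesis of this boron-tethered diene closes the six-membered oxaborinine, whose ring size forces the Z trisubstituted olefin needed in step 6 (boron-tethered RCM); the carbinol centre is untouched.

**Step 6**
Reactants: 11 (6S)-6-[3-({[tert-butyl(dimethyl)silyl]oxy}methyl)furan-2-yl]-4-methyl-2-(propan-2-yloxy)-3,6-dihydro-2H-1,2-oxaborinine
Product: 15 (4S,5S,6S)-2-({[tert-butyl(dimethyl)silyl]oxy}methyl)-4,6-dihydroxy-5-(prop-1-en-2-yl)cyclohex-2-en-1-one, via furan endoperoxide 12 (not isolated), via Z-keto-enal 13 (not isolated), via bicyclic borate 14 (not isolated)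
Conditions: O2, hν (white LED), tetraphenylporphyrin (1 mol %), CH2Cl2 (0.01 M), −78 °C; Me2S (2 equiv), −78 °C → rt; MeOH, evaporate (×3); SiO2
Reagents that add atoms: oxygen, O=O
Why: Proposed new method: singlet oxygen adds [4+2] across the furan (the most electron-rich diene in 11), Me2S reduces endoperoxide 12 to the (Z)-4-oxo-2-enal 13, and the freed aldehyde is attacked by the γ-carbon of the allylboronate held on O-6 while boron moves from carbon to the aldehyde oxygen (allylboration with allylic transposition, giving the isopropenyl group and borate 14, which methanol strips to diol 15). The closest known reaction types are the photooxygenation/Me2S opening of 2-alkylfurans to cis-enediones, the addition of six-membered cyclic allylboronic esters made by boron-tethered RCM to aldehydes, and intramolecular allylborations; using both tethers at once is the new element. One C–C bond closes two rings, the cyclohexenone by 6-exo-trig attack on the formyl carbon and the 1,3,2-dioxaborinane by the new B–O bond while the oxaborinine opens; because O-6 spans boron and the allyl γ-carbon, the six-centre B–O=C···C=C–C array must be a boat, i.e. a bicyclo[2.2.2] transition state, with the C-1–C-3 chain lying between its two oxygen-bearing bridges. The new stereocentre C-4 is controlled by the boron bridge (both oxygens on one boron, so C-4–O is cis to C-6–O) and the new stereocentre C-5 by the oxaborinine ring (O-6 and the allyl unit are tied cis, so the isopropenyl group emerges cis to both oxygens); with C-6 fixed in step 3 no other diastereomeric cage can join the two carbons, and the Z-enal geometry that closure needs is inherited from the furan ring. The step needs chemoselective oxidation, secured by the much higher singlet-oxygen reactivity of a 2,3-dialkylfuran over a trisubstituted olefin at −78 °C and the inertness of the boronate to Me2S, and intra- over intermolecular allyl transfer, secured by dilution and the absence of any other aldehyde or free hydroxyl (a free 6-OH would instead close to a pyranone lactol).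

**Step 7**
Reactants: 15 (4S,5S,6S)-2-({[tert-butyl(dimethyl)silyl]oxy}methyl)-4,6-dihydroxy-5-(prop-1-en-2-yl)cyclohex-2-en-1-one
Product: 16 (4S,5S,6S)-2-({[tert-butyl(dimethyl)silyl]oxy}methyl)-4,6-dihydroxy-5-(propan-2-yl)cyclohex-2-en-1-one
Conditions: H2 (1 atm), RhCl(PPh3)3 (5 mol %), benzene, rt
Reagents that add atoms: none
Why: Wilkinson's catalyst hydrogenates the 1,1-disubstituted isopropenyl olefin far faster than the trisubstituted, conjugated ring olefin (the carvone → carvotanacetone selectivity), and no stereocentre is created because C-5 is already set.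

**Step 8**
Reactants: 16 (4S,5S,6S)-2-({[tert-butyl(dimethyl)silyl]oxy}methyl)-4,6-dihydroxy-5-(propan-2-yl)cyclohex-2-en-1-one; 17 (2Z)-2-methylbut-2-enoic acid (angelic acid)
Product: 19 (4S,5R,6S)-2-({[tert-butyl(dimethyl)silyl]oxy}methyl)-6-hydroxy-4-{[(2Z)-2-methylbut-2-enoyl]oxy}-5-(propan-2-yl)cyclohex-2-en-1-one, via angelic mixed anhydride 18 (not isolated)
Conditions: 17 (1.1 equiv), 2,4,6-trichlorobenzoyl chloride, Et3N, toluene, rt; filter; add 16, toluene, 60 °C (no DMAP)
Reagents that add atoms: none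
Why: The allylic 4-OH should be the more nucleophilic hydroxyl (the 6-OH is deactivated by the adjacent ketone), and the pre-formed Yamaguchi mixed anhydride acylates it with retention under near-neutral, DMAP-free conditions that do not isomerise the (Z)-angeloyl group to tigloyl.

**Step 9**
Reactants: 20 {[tert-butyl(dimethyl)silyl]oxy}acetaldehyde; 21 ethyl 2-(triphenyl-λ5-phosphanylidene)propanoate
Product: 22 ethyl (2E)-4-{[tert-butyl(dimethyl)silyl]oxy}-2-methylbut-2-enoate
Conditions: CH2Cl2, rt
Reagents that add atoms: none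
Why: Wittig olefination with a stabilised α-methyl ylide gives the (E)-trisubstituted enoate.

**Step 10**
Reactants: 22 ethyl (2E)-4-{[tert-butyl(dimethyl)silyl]oxy}-2-methylbut-2-enoate
Product: 23 (2E)-4-{[tert-butyl(dimethyl)silyl]oxy}-2-methylbut-2-enoic acid
Conditions: LiOH, THF/H2O, 0 °C → rt; 1 M HCl to pH 4, 0 °C
Reagents that add atoms: lithium hydroxide, [Li+].[OH-]
Why: Saponification of the ethyl ester under mild conditions that the primary TBS ether and the E olefin tolerate.

**Step 11**
Reactants: 19 (4S,5R,6S)-2-({[tert-butyl(dimethyl)silyl]oxy}methyl)-6-hydroxy-4-{[(2Z)-2-methylbut-2-enoyl]oxy}-5-(propan-2-yl)cyclohex-2-en-1-one; 23 (2E)-4-{[tert-butyl(dimethyl)silyl]oxy}-2-methylbut-2-enoic acid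
Product: 24 (4S,5S,6S)-2-({[tert-butyl(dimethyl)silyl]oxy}methyl)-6-{[(2E)-4-{[tert-butyl(dimethyl)silyl]oxy}-2-methylbut-2-enoyl]oxy}-4-{[(2Z)-2-methylbut-2-enoyl]oxy}-5-(propan-2-yl)cyclohex-2-en-1-one
Conditions: DCC, DMAP (10 mol %), CH2Cl2, 0 °C → rt
Reagents that add atoms: none
Why: Steglich esterification of the remaining α-ketol hydroxyl proceeds with retention at C-6, the (E)-acid being the geometrically stable isomer, while low temperature and catalytic DMAP limit base-induced elimination or aromatisation.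

**Step 12**
Reactants: 24 (4S,5S,6S)-2-({[tert-butyl(dimethyl)silyl]oxy}methyl)-6-{[(2E)-4-{[tert-butyl(dimethyl)silyl]oxy}-2-methylbut-2-enoyl]oxy}-4-{[(2Z)-2-methylbut-2-enoyl]oxy}-5-(propan-2-yl)cyclohex-2-en-1-one
Product: 25 (4S,5S,6S)-6-{[(2E)-4-hydroxy-2-methylbut-2-enoyl]oxy}-2-(hydroxymethyl)-4-{[(2Z)-2-methylbut-2-enoyl]oxy}-5-(propan-2-yl)cyclohex-2-en-1-one
Conditions: HF·pyridine, pyridine, THF, 0 °C → rt
Reagents that add atoms: none
Why: Buffered HF·pyridine cleaves both primary TBS ethers (fluoride-driven Si–O cleavage) without touching the esters, the angelate geometry or the base-sensitive α-acyloxy enone.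

**Compound list**
1 | furan-3-ylmethanol | OCc1ccoc1 | starting material
2 | 2-lithio-3-(lithiooxymethyl)furan | [Li]OCc1ccoc1[Li] | intermediate
3 | 3-(hydroxymethyl)furan-2-carbaldehyde | O=Cc1occc1CO | intermediate
4 | 3-({[tert-butyl(dimethyl)silyl]oxy}methyl)furan-2-carbaldehyde | O=Cc1occc1CO[Si](C)(C)C(C)(C)C | intermediate
5 | (1S)-1-[3-({[tert-butyl(dimethyl)silyl]oxy}methyl)furan-2-yl]prop-2-en-1-ol | C=C[C@H](O)c1occc1CO[Si](C)(C)C(C)(C)C | intermediate
6 | triisopropyl borate | CC(C)OB(OC(C)C)OC(C)C | starting material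
7 | (2-methylprop-2-en-1-yl)magnesium chloride | CC(=C)C[Mg]Cl | starting material
8 | chloromagnesium (2-methylprop-2-en-1-yl)tri(propan-2-yloxy)borate | CC(=C)C[B-](OC(C)C)(OC(C)C)OC(C)C.[Mg+]Cl | intermediate
9 | dipropan-2-yl (2-methylprop-2-en-1-yl)boronate | CC(=C)CB(OC(C)C)OC(C)C | intermediate
10 | propan-2-yl (1S)-1-[3-({[tert-butyl(dimethyl)silyl]oxy}methyl)furan-2-yl]prop-2-en-1-yl (2-methylprop-2-en-1-yl)boronate | C=C[C@H](OB(OC(C)C)CC(C)=C)c1occc1CO[Si](C)(C)C(C)(C)C | intermediate
11 | (6S)-6-[3-({[tert-butyl(dimethyl)silyl]oxy}methyl)furan-2-yl]-4-methyl-2-(propan-2-yloxy)-3,6-dihydro-2H-1,2-oxaborinine | CC(C)OB1CC(C)=C[C@H](O1)c1occc1CO[Si](C)(C)C(C)(C)C | intermediate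
12 | furan endoperoxide of 11 (2,3,7-trioxabicyclo[2.2.1]hept-5-ene bearing the (6S)-oxaborinin-6-yl group at C-1 and CH2OTBS at C-6; both bridgehead diastereomers) | CC(C)OB1CC(C)=C[C@H](O1)C23OOC(O2)C=C3CO[Si](C)(C)C(C)(C)C | intermediate
13 | (2Z)-3-({[tert-butyl(dimethyl)silyl]oxy}methyl)-4-[(6S)-4-methyl-2-(propan-2-yloxy)-3,6-dihydro-2H-1,2-oxaborinin-6-yl]-4-oxobut-2-enal | O=C/C=C(/CO[Si](C)(C)C(C)(C)C)C(=O)[C@H]1OB(OC(C)C)CC(C)=C1 | intermediate
14 | (1S,5S,9S)-7-({[tert-butyl(dimethyl)silyl]oxy}methyl)-3-(propan-2-yloxy)-9-(prop-1-en-2-yl)-2,4-dioxa-3-borabicyclo[3.3.1]non-6-en-8-one (boron bridges O-4 and O-6 of the cyclohexenone, isopropenyl cis to both) | CC(C)OB1O[C@H]2C=C(CO[Si](C)(C)C(C)(C)C)C(=O)[C@@H](O1)[C@H]2C(C)=C | intermediate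
15 | (4S,5S,6S)-2-({[tert-butyl(dimethyl)silyl]oxy}methyl)-4,6-dihydroxy-5-(prop-1-en-2-yl)cyclohex-2-en-1-one (all-cis) | O[C@H]1C=C(CO[Si](C)(C)C(C)(C)C)C(=O)[C@@H](O)[C@H]1C(C)=C | intermediate
16 | (4S,5S,6S)-2-({[tert-butyl(dimethyl)silyl]oxy}methyl)-4,6-dihydroxy-5-(propan-2-yl)cyclohex-2-en-1-one (all-cis) | O[C@H]1C=C(CO[Si](C)(C)C(C)(C)C)C(=O)[C@@H](O)[C@H]1C(C)C | intermediate
17 | (2Z)-2-methylbut-2-enoic acid (angelic acid) | C/C=C(/C)C(=O)O | starting material
18 | (2Z)-2-methylbut-2-enoic 2,4,6-trichlorobenzoic anhydride | C/C=C(/C)C(=O)OC(=O)c1c(Cl)cc(Cl)cc1Cl | intermediate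
19 | (4S,5R,6S)-2-({[tert-butyl(dimethyl)silyl]oxy}methyl)-6-hydroxy-4-{[(2Z)-2-methylbut-2-enoyl]oxy}-5-(propan-2-yl)cyclohex-2-en-1-one (all-cis; the 5R label is a CIP priority change only) | C/C=C(/C)C(=O)O[C@H]1C=C(CO[Si](C)(C)C(C)(C)C)C(=O)[C@@H](O)[C@H]1C(C)C | intermediate
20 | {[tert-butyl(dimethyl)silyl]oxy}acetaldehyde | O=CCO[Si](C)(C)C(C)(C)C | starting material
21 | ethyl 2-(triphenyl-λ5-phosphanylidene)propanoate | CCOC(=O)C(C)=P(c1ccccc1)(c1ccccc1)c1ccccc1 | starting material
22 | ethyl (2E)-4-{[tert-butyl(dimethyl)silyl]oxy}-2-methylbut-2-enoate | CCOC(=O)/C(C)=C/CO[Si](C)(C)C(C)(C)C | intermediate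
23 | (2E)-4-{[tert-butyl(dimethyl)silyl]oxy}-2-methylbut-2-enoic acid | OC(=O)/C(C)=C/CO[Si](C)(C)C(C)(C)C | intermediate
24 | (4S,5S,6S)-2-({[tert-butyl(dimethyl)silyl]oxy}methyl)-6-{[(2E)-4-{[tert-butyl(dimethyl)silyl]oxy}-2-methylbut-2-enoyl]oxy}-4-{[(2Z)-2-methylbut-2-enoyl]oxy}-5-(propan-2-yl)cyclohex-2-en-1-one | C/C=C(/C)C(=O)O[C@H]1C=C(CO[Si](C)(C)C(C)(C)C)C(=O)[C@@H](OC(=O)/C(C)=C/CO[Si](C)(C)C(C)(C)C)[C@H]1C(C)C | intermediate
25 | (4S,5S,6S)-6-{[(2E)-4-hydroxy-2-methylbut-2-enoyl]oxy}-2-(hydroxymethyl)-4-{[(2Z)-2-methylbut-2-enoyl]oxy}-5-(propan-2-yl)cyclohex-2-en-1-one (CNP0281432.2) | C/C=C(/C)C(=O)O[C@H]1C=C(CO)C(=O)[C@@H](OC(=O)/C(C)=C/CO)[C@H]1C(C)C | target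

**Step count and risks**
Total steps: 12. Longest linear sequence: 9 steps (1, 2, 3, 5, 6, 7, 8, 11, 12).

Step 6 (tethered allylboration cascade). The allylboronate olefin or its C–B bond may be oxidised in competition with the furan, or the boat-shaped allyl transfer may be slower than Z→E isomerisation or decomposition of the keto-enal. The fallback uses known chemistry: a carbonyl-ene closure of the same bond, then inversion of both carbinol centres as the esters are put on. It sets out from aldehyde 4 and comes back at diester 24. Enantioselective addition of bis(2-methylprop-1-enyl)zinc with the (2R)-amino-alcohol ligand gives (1R)-1-[3-({[tert-butyl(dimethyl)silyl]oxy}methyl)furan-2-yl]-3-methylbut-2-en-1-ol F1, which is silylated (TESCl, imidazole) to its triethylsilyl ether F2. Photooxygenation/Me2S opens the furan to the (2Z,5R)-keto-enal F3. A Type I carbonyl-ene cyclisation (Me2AlCl, CH2Cl2, −78 °C) should then close the C-4–C-5 bond through the chair in which the formyl oxygen, the olefin and the silyloxy group are equatorial (A1,3 strain keeps H-6 in the olefin plane), giving the all-trans (4R,5S,6R)-hydroxy enone F4. Wilkinson hydrogenation gives the isopropyl compound F5. Mitsunobu esterification with angelic acid 17 (PPh3, DIAD) inverts C-4 to the (4S)-angelate F6. PPTS/MeOH removes the TES group to give the 6-epi alcohol F7, and a second Mitsunobu reaction with acid 23 inverts C-6 and delivers 24.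

Step 8 (regioselective mono-angeloylation). Discrimination between the two secondary hydroxyls may be poor, or the acyl group may migrate between the cis-1,3 oxygens. The fallback reverses the order and uses chelation-directed acylation; it sets out from diol 16 and comes back at 24. Acid 23 is converted with DCC (0.5 equiv) into its symmetrical anhydride F8. With catalytic CeCl3 in THF this should acylate the ketone-chelated α-ketol hydroxyl first, giving the 6-O-acyl 4-alcohol F9. Angeloylation of the one remaining hydroxyl with mixed anhydride 18 (conditions of step 8) gives 24.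

Step 3 (enantioselective vinylation). Uncatalysed background addition (residual magnesium salts, ortho-substituted heteroaryl aldehyde) may erode the enantioselectivity. The fallback is a resolution; it sets out from 4 and comes back at 5. Vinylmagnesium bromide gives the racemic carbinol F10. Lipase-catalysed transesterification (Candida antarctica lipase B, vinyl acetate, hexane) should acetylate the (R)-enantiomer to the (R)-acetate F11 and leave the (S)-carbinol 5, which is separated by chromatography.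

**Further compounds**
F1 | step 6 | (1R)-1-[3-({[tert-butyl(dimethyl)silyl]oxy}methyl)furan-2-yl]-3-methylbut-2-en-1-ol | CC(C)=C[C@@H](O)c1occc1CO[Si](C)(C)C(C)(C)C
F2 | step 6 | tert-butyl(dimethyl)({2-[(1R)-3-methyl-1-[(triethylsilyl)oxy]but-2-en-1-yl]furan-3-yl}methoxy)silane | CC(C)=C[C@@H](O[Si](CC)(CC)CC)c1occc1CO[Si](C)(C)C(C)(C)C
F3 | step 6 | (2Z,5R)-3-({[tert-butyl(dimethyl)silyl]oxy}methyl)-7-methyl-4-oxo-5-[(triethylsilyl)oxy]octa-2,6-dienal | O=C/C=C(/CO[Si](C)(C)C(C)(C)C)C(=O)[C@H](O[Si](CC)(CC)CC)C=C(C)C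
F4 | step 6 | (4R,5S,6R)-2-({[tert-butyl(dimethyl)silyl]oxy}methyl)-4-hydroxy-5-(prop-1-en-2-yl)-6-[(triethylsilyl)oxy]cyclohex-2-en-1-one | O[C@@H]1C=C(CO[Si](C)(C)C(C)(C)C)C(=O)[C@H](O[Si](CC)(CC)CC)[C@H]1C(C)=C
F5 | step 6 | (4R,5S,6R)-2-({[tert-butyl(dimethyl)silyl]oxy}methyl)-4-hydroxy-5-(propan-2-yl)-6-[(triethylsilyl)oxy]cyclohex-2-en-1-one | O[C@@H]1C=C(CO[Si](C)(C)C(C)(C)C)C(=O)[C@H](O[Si](CC)(CC)CC)[C@H]1C(C)C
F6 | step 6 | (4S,5S,6R)-2-({[tert-butyl(dimethyl)silyl]oxy}methyl)-4-{[(2Z)-2-methylbut-2-enoyl]oxy}-5-(propan-2-yl)-6-[(triethylsilyl)oxy]cyclohex-2-en-1-one | C/C=C(/C)C(=O)O[C@H]1C=C(CO[Si](C)(C)C(C)(C)C)C(=O)[C@H](O[Si](CC)(CC)CC)[C@H]1C(C)C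
F7 | step 6 | (4S,5R,6R)-2-({[tert-butyl(dimethyl)silyl]oxy}methyl)-6-hydroxy-4-{[(2Z)-2-methylbut-2-enoyl]oxy}-5-(propan-2-yl)cyclohex-2-en-1-one | C/C=C(/C)C(=O)O[C@H]1C=C(CO[Si](C)(C)C(C)(C)C)C(=O)[C@H](O)[C@H]1C(C)C
F8 | step 8 | (2E)-4-{[tert-butyl(dimethyl)silyl]oxy}-2-methylbut-2-enoic anhydride | O=C(OC(=O)/C(C)=C/CO[Si](C)(C)C(C)(C)C)/C(C)=C/CO[Si](C)(C)C(C)(C)C
F9 | step 8 | (4S,5S,6S)-2-({[tert-butyl(dimethyl)silyl]oxy}methyl)-6-{[(2E)-4-{[tert-butyl(dimethyl)silyl]oxy}-2-methylbut-2-enoyl]oxy}-4-hydroxy-5-(propan-2-yl)cyclohex-2-en-1-one | O[C@H]1C=C(CO[Si](C)(C)C(C)(C)C)C(=O)[C@@H](OC(=O)/C(C)=C/CO[Si](C)(C)C(C)(C)C)[C@H]1C(C)C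
F10 | step 3 | racemic 1-[3-({[tert-butyl(dimethyl)silyl]oxy}methyl)furan-2-yl]prop-2-en-1-ol | C=CC(O)c1occc1CO[Si](C)(C)C(C)(C)C
F11 | step 3 | (1R)-1-[3-({[tert-butyl(dimethyl)silyl]oxy}methyl)furan-2-yl]prop-2-en-1-yl acetate | C=C[C@@H](OC(C)=O)c1occc1CO[Si](C)(C)C(C)(C)C
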